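Everything rests on cutting the C5'–C6' bond of ring B. Ring B is a resorcinol monomethyl ether: C2'–OH and C4'–OCH3 are meta, C1' carries the ring A aryloxy group and C6' a carbon substituent. The key step exploits this pattern, because it maps onto an open chain in which C2' and C6' are ketones, C1' the carbon between them, and C4'–C5' the β-carbon and methyl group of an (E)-β-methoxy enone. One base-mediated vinylogous aldol condensation forms C5'–C6', closes and aromatises ring B, and releases C2'–OH with C4'–OCH3 already in place. The precursor is thus a 2-aryloxy-1,3-diketone with a dimethoxyacetyl arm (masked C6' CH2OAc).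

Key step: step 4

Remarks before the steps
- Locants: unprimed atoms belong to ring A (the benzoate), primed atoms to ring B. In the open-chain heptenediones, C3 = C1', C4 = C2', C5 = C3', C6 = C4', C7 = C5' and C2 = C6'.
- Geometry: in the (E) enol ether, OCH3 outranks CH3. The C5' methyl and the C2' carbonyl therefore lie on the same side of C3'=C4'. All SMILES are drawn this way.
- The ring A phenol is left free on purpose. In the basic key step it is a lithium phenoxide chelated to the neighbouring ester, which makes the ester electron-rich and holds it in the plane of ring A. The five-membered Dieckmann-type attack of C1' on that ester (benzofuran-3-one formation) then has a poor electrophile and a poor trajectory. This choice also saves a protection and a deprotection.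
- The C1'–O bond is made last, by a neutral carbenoid insertion. No unstabilised C1' ketone enolate ever sits next to the ring A ester, and no enolate acylation has to compete with that cyclisation.
- Assumption: (E)-4-methoxypent-3-en-2-one is taken as a catalogue chemical; it is otherwise available in one operation from acetylacetone and trimethyl orthoformate under acid catalysis.

Step 1
Reactants: 1 (E)-4-methoxypent-3-en-2-one; 2 methyl dimethoxyacetate
Product: 3 (E)-1,1,6-trimethoxyhept-5-ene-2,4-dione
Conditions: LiN(SiMe3)2 (2.2 equiv), THF, −78 °C; then 2 (1.2 equiv), −78 to 0 °C; AcOH quench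
Reagents that add atoms: none
Why: Crossed Claisen condensation in which the silylamide removes the α'-methyl proton of the β-methoxy enone under kinetic control (cross-conjugated enolate, not the γ-anion), the activated and practically non-enolisable ester 2 acylates it, and the second equivalent of base stores the product as its diketonate, the (E) geometry of 1 being untouched.

Step 2
Reactants: 3 (E)-1,1,6-trimethoxyhept-5-ene-2,4-dione
Product: 4 (E)-3-diazo-1,1,6-trimethoxyhept-5-ene-2,4-dione
Conditions: 4-AcNHC6H4SO2N3 (1.1 equiv), Et3N, dry MeCN, 0 °C to rt
Reagents that add atoms: 4-acetamidobenzenesulfonyl azide, CC(=O)Nc1ccc(cc1)S(=O)(=O)N=[N+]=[N-]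
Why: Regitz diazo transfer in which Et3N ionises only the doubly activated C3 methylene (future C1'), the diketonate attacks the terminal nitrogen of the sulfonyl azide and the sulfonamide departs, while the dry, non-nucleophilic medium spares the dimethoxyacetyl group, the acetal and the enol ether.

Step 3
Reactants: 4 (E)-3-diazo-1,1,6-trimethoxyhept-5-ene-2,4-dione; 5 methyl 2,6-dihydroxy-4-methylbenzoate
Product: 6 methyl 2-hydroxy-4-methyl-6-{[(5E)-1,1,6-trimethoxy-2,4-dioxohept-5-en-3-yl]oxy}benzoate (racemic at C1')
Conditions: Rh2(OAc)4 (2 mol %), 5 (3 equiv), ClCH2CH2Cl, 70 °C, slow addition of 4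
Reagents that add atoms: none
Why: Dirhodium-carbenoid O–H insertion into a phenol, a known route from 2-diazo-1,3-dicarbonyl compounds to their 2-aryloxy derivatives, in which the electrophilic diacyl carbenoid should be captured by a phenol oxygen faster than it inserts into C–H bonds, the two hydroxyls of 5 are equivalent so that excess 5 and slow addition secure mono-insertion, the neutral medium avoids enolate chemistry at the ester, and C1' forms racemic and enolisable, which does not matter because it becomes aromatic.

Step 4
Reactants: 6 methyl 2-hydroxy-4-methyl-6-{[(5E)-1,1,6-trimethoxy-2,4-dioxohept-5-en-3-yl]oxy}benzoate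
Product: 8 methyl 2-[2-(dimethoxymethyl)-6-hydroxy-4-methoxyphenoxy]-6-hydroxy-4-methylbenzoate, via cyclic aldol 7 (not isolated)
Conditions: LiN(SiMe3)2 (4.5 equiv), THF, −78 °C to rt; AcOH, then aq NaH2PO4/Na2HPO4 (pH 7)
Reagents that add atoms: none
Why: The first two equivalents of base ionise the ring A phenol and C1'–H, further base reversibly takes a proton from the only acidic position left, the γ-methyl C5' of the β-methoxy enone, and the extended enolate adds through C5' to the C6' carbonyl to give the aldolate of 7; E1cB loss of water across C1'–C6', finished in the acetate buffer formed on quenching, gives a cross-conjugated dienone that shifts a C5' proton to oxygen and becomes the C2' phenol. The closest known reaction type is the biomimetic aldol-type aromatisation of open-chain 1,3,5-tricarbonyl compounds and their mono enol ethers to 5-substituted resorcinols. Ring B closes in the 6-(enolendo)-exo-trig mode, since C5' and C4' of the reacting enolate double bond both lie inside the new ring while the C6' oxygen stays outside. No stereocentre has to be controlled, because C1' and C6' of 7 both become aromatic carbons. The step needs carbon closure from C5' to C6' only, and the substrate secures it: the (E) enol ether puts the C5' methyl on the side of C2', closure through C3' would give a four-membered ring, the acetal-bearing acyl group cannot furnish a rival enolate and its two oxygens raise the electrophilicity of C6', γ-deprotonation switches off C4' as acceptor for the enolate oxygen (4-pyranone formation), a bulky silylamide adds to neither carbonyl so acyl cleavage is avoided, and the lithium phenoxide keeps the ring A ester unreactive towards C1'. The weak point is that C6' belongs to the C1' diketonate and that closure requires rotation about C1'–C2' out of the lithium chelate, which is why a base that deprotonates C5' reversibly, an excess of it and warming to room temperature are chosen.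

Step 5
Reactants: 8 methyl 2-[2-(dimethoxymethyl)-6-hydroxy-4-methoxyphenoxy]-6-hydroxy-4-methylbenzoate
Product: 9 methyl 2-(2-formyl-6-hydroxy-4-methoxyphenoxy)-6-hydroxy-4-methylbenzoate
Conditions: p-TsOH·H2O (5 mol %), acetone–H2O, rt
Reagents that add atoms: water, O
Why: Acid-catalysed acetal hydrolysis, in which the benzylic dimethyl acetal is by far the most acid-labile group while the diaryl ether, the hindered ester and the aryl methyl ether are inert to catalytic sulfonic acid in wet acetone.

Step 6
Reactants: 9 methyl 2-(2-formyl-6-hydroxy-4-methoxyphenoxy)-6-hydroxy-4-methylbenzoate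
Product: 10 methyl 2-hydroxy-6-[2-hydroxy-6-(hydroxymethyl)-4-methoxyphenoxy]-4-methylbenzoate
Conditions: NaBH4 (1.5 equiv), MeOH–THF, 0 °C; aq NH4Cl
Reagents that add atoms: none
Why: Chemoselective borohydride reduction, since NaBH4 at 0 °C reduces the aryl aldehyde quickly but not the hindered, hydrogen-bonded salicylate ester, and eight-membered lactonisation of the new alcohol onto that ester is too slow to interfere in the cold.

Step 7
Reactants: 10 methyl 2-hydroxy-6-[2-hydroxy-6-(hydroxymethyl)-4-methoxyphenoxy]-4-methylbenzoate
Product: 11 betaethrin A, methyl 2-[2-(acetoxymethyl)-6-hydroxy-4-methoxyphenoxy]-6-hydroxy-4-methylbenzoate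
Conditions: PPh3 (1.3 equiv), diisopropyl azodicarboxylate (1.3 equiv), AcOH (3 equiv), THF, 0 °C to rt
Reagents that add atoms: acetic acid, CC(=O)O
Why: Mitsunobu esterification, in which only the aliphatic alcohol can be converted into an alkoxyphosphonium leaving group and displaced, and acetic acid, far more acidic than either phenol, supplies the nucleophile, so that the primary benzylic carbon is acetoxylated by SN2 substitution while C2'–OH (meta to C6', hence no quinone methide pathway) and the ring A OH stay free.

Compound list
1 | (E)-4-methoxypent-3-en-2-one | CC(=O)/C=C(\C)OC | starting material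
2 | methyl dimethoxyacetate | COC(OC)C(=O)OC | starting material
3 | (E)-1,1,6-trimethoxyhept-5-ene-2,4-dione (largely enolised) | COC(OC)C(=O)CC(=O)/C=C(\C)OC | intermediate
4 | (E)-3-diazo-1,1,6-trimethoxyhept-5-ene-2,4-dione | COC(OC)C(=O)C(=[N+]=[N-])C(=O)/C=C(\C)OC | intermediate
5 | methyl 2,6-dihydroxy-4-methylbenzoate | COC(=O)c1c(O)cc(C)cc1O | starting material
6 | methyl 2-hydroxy-4-methyl-6-{[(5E)-1,1,6-trimethoxy-2,4-dioxohept-5-en-3-yl]oxy}benzoate (C1' racemic, enolisable) | COC(=O)c1c(O)cc(C)cc1OC(C(=O)C(OC)OC)C(=O)/C=C(\C)OC | intermediate
7 | methyl 2-{[2-(dimethoxymethyl)-2-hydroxy-4-methoxy-6-oxocyclohex-4-en-1-yl]oxy}-6-hydroxy-4-methylbenzoate (racemic diastereomer mixture, both centres lost on aromatisation; not isolated) | COC(=O)c1c(O)cc(C)cc1OC1C(=O)C=C(OC)CC1(O)C(OC)OC | intermediate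
8 | methyl 2-[2-(dimethoxymethyl)-6-hydroxy-4-methoxyphenoxy]-6-hydroxy-4-methylbenzoate | COC(=O)c1c(O)cc(C)cc1Oc1c(O)cc(OC)cc1C(OC)OC | intermediate
9 | methyl 2-(2-formyl-6-hydroxy-4-methoxyphenoxy)-6-hydroxy-4-methylbenzoate | COC(=O)c1c(O)cc(C)cc1Oc1c(O)cc(OC)cc1C=O | intermediate
10 | methyl 2-hydroxy-6-[2-hydroxy-6-(hydroxymethyl)-4-methoxyphenoxy]-4-methylbenzoate | COC(=O)c1c(O)cc(C)cc1Oc1c(O)cc(OC)cc1CO | intermediate
11 | betaethrin A | COC(=O)c1c(O)cc(C)cc1Oc1c(O)cc(OC)cc1COC(C)=O | target

Total step count: 7. Longest linear sequence: 7 (1 to 3, 4, 6, 8, 9, 10, 11).

Steps most likely to fail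

Step 4 (key step). Once the first protons are gone, C6' is part of the C1' diketonate, so the polyanion may fail to close. On warming or on the quench, the material could then be consumed in two ways: O-cyclisation of the C6' enolate oxygen onto C4' with loss of methanol, or attack of C1' on the ring A ester. The fallback reverses the order of ring closure and ether formation, setting out from 4 and coming back at 8. Diazo diketone 4 has no hydrogen at C1' and cannot be switched off by deprotonation. LiN(SiMe3)2 (one equivalent, THF, −78 to 0 °C) should remove a C5' proton, and the same C5'-to-C6' aldol condensation follows. Loss of water on mildly acidic work-up should then give the ortho-quinone diazide 6-diazo-5-(dimethoxymethyl)-3-methoxycyclohexa-2,4-dien-1-one F1. Rh2(OAc)4-catalysed O–H insertion of F1 into an excess of 5 makes the C1'–O bond on the finished ring and gives 8. This reaction type is known for diazonaphthoquinones and hydroxylic partners.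

Step 3. Capture of the carbenoid by a hydrogen-bonded, ester-flanked phenol may be slow. Intramolecular C–H insertion (acetal OCH3 or C5' methyl), Wolff rearrangement or a second insertion into the product could then compete. The fallback replaces carbene chemistry with ionic C–O bond formation, setting out from 3 and coming back at 6. Chlorination of the diketone enol with N-chlorosuccinimide (CH2Cl2, 0 °C) should give (E)-3-chloro-1,1,6-trimethoxyhept-5-ene-2,4-dione F2. Displacement of chloride by the phenoxide of 5 (excess 5, K2CO3, acetone, rt) then gives 6. This is the usual way from 3-chloropentane-2,4-dione to 3-aryloxypentane-2,4-diones.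

Step 7. Chemoselectivity may erode, with a phenol oxygen of a second molecule competing with acetate for the activated benzylic carbon and building oligomers. The fallback is exhaustive acylation followed by selective deacylation, setting out from 10 and coming back at 11. Ac2O and pyridine convert 10 into the triacetate methyl 2-acetoxy-6-[2-acetoxy-6-(acetoxymethyl)-4-methoxyphenoxy]-4-methylbenzoate F3. NH4OAc in aqueous methanol at rt then cleaves only the two aryl acetates, whose phenoxide leaving groups make them far more reactive than the alkyl acetate.

Further compounds
F1 | step 4 | 6-diazo-5-(dimethoxymethyl)-3-methoxycyclohexa-2,4-dien-1-one | COC(OC)C1=CC(OC)=CC(=O)C1=[N+]=[N-]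
F2 | step 3 | (E)-3-chloro-1,1,6-trimethoxyhept-5-ene-2,4-dione (racemic) | COC(OC)C(=O)C(Cl)C(=O)/C=C(\C)OC
F3 | step 7 | methyl 2-acetoxy-6-[2-acetoxy-6-(acetoxymethyl)-4-methoxyphenoxy]-4-methylbenzoate | COC(=O)c1c(OC(C)=O)cc(C)cc1Oc1c(OC(C)=O)cc(OC)cc1COC(C)=O
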